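The rate constants are assumed; the rest is arithmetic.

The pitfall I nearly fell into was reading the opening ratio of two rates as the share of target, as if that ratio held for the whole run.

    2 starting material → self-condensation product (k1 = 1.31 M⁻¹ h⁻¹)
    catalyst intermediate A ⇌ catalyst intermediate B (K2 = 1.68, k2 = 0.756 h⁻¹)
    catalyst intermediate B → free catalyst + target (k3 = 0.172 h⁻¹)
    starting material + free catalyst → catalyst intermediate A (k4 = 2.37 M⁻¹ h⁻¹)

starting material 0.30 M; free catalyst 30 mM; time 15 d

1. why nothing more happens at 15 d, or that something still does (all of the starting material has reacted / forward and back rates have come level / no working catalyst is left / it is still moving)
2. amount of target at 15 d, in percent of the starting material charged

- percent here means starting material units held: one self-condensation product counts as two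
- a step written with two of one species runs at k times the square of its concentration and takes two of it each time
- the reaction counts as stopped when no species that holds the starting material changes by six tenths of a point or more over the second half of the time
- run time (flask): 15 d

At the start, starting material went to self-condensation 11.1 times as fast as to capture by free catalyst, a selectivity factor. But self-condensation follows the square of the fraction of the charge left and capture follows that fraction times the fraction of the catalyst that is free, so the ratio goes with the first fraction divided by the second.

I took two extreme flasks. In the first, the catalyst never came back, which meant one turnover and up to 10.0% of the charge. In the second, the catalyst stayed free throughout. Summing the capture share over the falling fraction gave the natural log of one plus the opening ratio, divided by that ratio: 22.5%, which I call the free-catalyst share, or 2.25 turnovers.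

The real flask had to lie between them. Catalyst intermediate B had a half-life of 4.03 h by step 3, and the bulk of the starting material had a first half-life of 1.27 h by self-condensation, shorter than that, so the bulk saw about one pass. The tail, where the two routes draw level, had a time of 14.1 h, longer than that half-life of catalyst intermediate B, so the catalyst could return there. I settled midway, at 16.3%. Both exits from the starting material run one way, and the run time is 25.6 tail times, so my call was: all of the starting material has reacted.

The forecast gave all of the starting material has reacted and 16%, holding that capture “mainly wins the low-concentration tail”.

The flask gave all of the starting material has reacted, with target at 15.4%, or 1.54 turnovers. Self-condensation ran first, with half of its turnover done by 1.00 h, while capture reached that mark at 0.189 d; by 1.50 d the flask held 1.24% starting material and 84.5% self-condensation product, and at 15.0 d 100% of the catalyst was free. The flask thus reached 0.684 of its free-catalyst share. For the neighbour flask with 0.018 M of free catalyst, that share comes to 16.1%, and its target stood at 10.8%, a fraction of 0.671.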